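The hexasubstituted benzene ring (C4a, C5, C6, C7, C8, C8a) is disconnected at the C4a–C5 bond. Since the C5 and C8 hydroxyls are para and C6 (acyl) and C7 (methoxy) are neighbours, C5–C8 can come from a cyclobutenedione carrying methoxy and the masked acyl group, and C8a/C4a from the enol ether of a preformed dihydropyran. Heating hydroxycyclobutenone 14 should open the small ring to a dienylketene and close the hydroquinone ring onto the pyran in one operation. In 14 the ketone is a dithiane and pyran C4 bears a silyloxy group (TIPS, not TBS, for clean lithiation) that later departs to give the C3–C4 alkene.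

Key step: step 6

Assumption 1: the target has no stereocentre, so the "single enantiomer" is the one achiral compound; the carbinol and C4 centres of intermediates are carried as racemates or diastereomer mixtures and are erased before the end.
Assumption 2: pyranone 9 is taken as a catalogue compound.

Step 1
Reactants: 1 3-phenylpropanal; 2 propane-1,3-dithiol
Product: 3 2-(2-phenylethyl)-1,3-dithiane
Conditions: BF3·OEt2 (10 mol %), CH2Cl2, 0 °C → rt
Reagents that add atoms: none
Why: Lewis-acid-catalysed dithioacetalisation of an unhindered aldehyde (first half of a Corey–Seebach umpolung) is reliable and creates no stereocentre.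

Step 2
Reactants: 3 2-(2-phenylethyl)-1,3-dithiane; 4 dimethyl squarate
Product: 8 3-methoxy-4-[2-(2-phenylethyl)-1,3-dithian-2-yl]cyclobut-3-ene-1,2-dione, via lithiodithiane 5 (not isolated), via lithium alkoxide 6 (not isolated), via trifluoroacetate 7 (not isolated)
Conditions: n-BuLi (1.05 equiv), THF, −30 °C; add to 4 (1.1 equiv), THF, −78 °C; TFAA (1.3 equiv), −78 °C; H2O, → rt
Reagents that add atoms: water, O
Why: Corey–Seebach lithiation gives the dithianyl anion, which adds 1,2 to a squarate carbonyl, and the trifluoroacetylated adduct then ionises with methoxy assistance, takes up water at the methoxy-bearing terminus and loses methanol (the standard squarate 1,2-addition/carbonyl transposition), the positive charge sitting on the oxocarbenium carbon remote from sulfur.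

Step 3
Reactants: 9 2,2-dimethyl-2,3-dihydro-4H-pyran-4-one
Product: 10 2,2-dimethyl-3,4-dihydro-2H-pyran-4-ol (racemic)
Conditions: NaBH4, CeCl3·7H2O, MeOH, −40 → 0 °C
Reagents that add atoms: none
Why: Luche 1,2-reduction of the vinylogous-ester carbonyl should give the glycal-like allylic alcohol without conjugate reduction; the C4 carbinol centre forms as a racemate and is removed in step 7.

Step 4
Reactants: 10 2,2-dimethyl-3,4-dihydro-2H-pyran-4-ol
Product: 11 [(2,2-dimethyl-3,4-dihydro-2H-pyran-4-yl)oxy]tri(propan-2-yl)silane (racemic)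
Conditions: TIPSCl, imidazole, DMAP (cat.), DMF, rt
Reagents that add atoms: chlorotri(propan-2-yl)silane (TIPSCl), CC(C)[Si](Cl)(C(C)C)C(C)C
Why: Silylation of a secondary alcohol under basic conditions avoids Ferrier-type ionisation of the allylic C–O bond, and TIPS (no Si–CH3 group) is preferred to TBS because it cannot be metalated competitively in step 5.

Step 5
Reactants: 11 [(2,2-dimethyl-3,4-dihydro-2H-pyran-4-yl)oxy]tri(propan-2-yl)silane; 8 3-methoxy-4-[2-(2-phenylethyl)-1,3-dithian-2-yl]cyclobut-3-ene-1,2-dione
Product: 14 4-[2,2-dimethyl-4-(triisopropylsilyloxy)-3,4-dihydro-2H-pyran-6-yl]-4-hydroxy-3-methoxy-2-[2-(2-phenylethyl)-1,3-dithian-2-yl]cyclobut-2-en-1-one (racemic diastereomer mixture), via vinyllithium 12 (not isolated), via lithium alkoxide 13 (not isolated)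
Conditions: 11 (1.5 equiv), t-BuLi (1.3 equiv), THF, −78 → 0 °C; add to 8 (1.0 equiv), THF, −78 °C; aq. NH4Cl
Reagents that add atoms: none
Why: C6–H lithiation next to the ring oxygen follows the C1-lithiation of silyl-protected glycals, and the alkenyllithium should add 1,2 to the more electrophilic ketone carbonyl of 8 (the one beside the methoxy-bearing carbon, not the vinylogous-ester carbonyl shielded by the dithiane), with t-BuLi kept substoichiometric to 11 so that no free alkyllithium meets 8; the carbinol centre forms without control and is erased in step 6.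

Step 6
Reactants: 14 4-[2,2-dimethyl-4-(triisopropylsilyloxy)-3,4-dihydro-2H-pyran-6-yl]-4-hydroxy-3-methoxy-2-[2-(2-phenylethyl)-1,3-dithian-2-yl]cyclobut-2-en-1-one
Product: 17 7-methoxy-2,2-dimethyl-6-[2-(2-phenylethyl)-1,3-dithian-2-yl]-4-(triisopropylsilyloxy)chromane-5,8-diol (racemic), via dienylketene 15 (not isolated), via cyclohexadienone 16 (not isolated)
Conditions: PhMe (degassed, 0.02 M), 110 °C, Ar
Reagents that add atoms: none
Why: Heating should trigger a conrotatory 4π electrocyclic opening of the cyclobutenone C1–C4 bond to dienylketene 15, in which the donor hydroxyl has turned outward (torquoselectivity) so that the dihydropyranyl group points inward and its C5=C6 enol-ether bond lies next to the ketene carbon. A thermal disrotatory 6π electrocyclisation then joins the ketene carbon to pyran C5, closing the six-membered carbocycle ortho-fused to the existing pyran (the chromane C4a–C5 bond) to give dienone 16, which aromatises by enolisation to hydroquinone 17. The closest known reaction type is the Moore rearrangement of 4-alkenyl-4-hydroxycyclobutenones, 2-dihydropyranyl cases included. No new stereocentre survives: the transient C4a centre of 16 is lost on enolisation, the carbinol carbon becomes aromatic C8, and the C4 silyloxy centre is carried unchanged as a racemate. The step needs the ring order OH/dithianyl/OMe/OH, already fixed by the regioselective addition of step 5, and C–C closure in preference to attack of the hydroxyl on the ketene, which the outward rotation of the OH secures by placing it away from the ketene carbon.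

Step 7
Reactants: 17 7-methoxy-2,2-dimethyl-6-[2-(2-phenylethyl)-1,3-dithian-2-yl]-4-(triisopropylsilyloxy)chromane-5,8-diol
Product: 18 7-methoxy-2,2-dimethyl-6-[2-(2-phenylethyl)-1,3-dithian-2-yl]-2H-chromene-5,8-diol
Conditions: p-TsOH·H2O (10 mol %), PhMe (degassed), 80 °C
Reagents that add atoms: none
Why: Acid-catalysed E1 elimination: the benzylic C4–O bond, ortho to the C5 hydroxyl and para to the C7 methoxy, should ionise with loss of silanol to an o-quinone-methide-type cation that sheds a C3 proton to give the conjugated 2H-chromene and so removes the last stereocentre, while the fully substituted arene offers no site for Friedel–Crafts side reactions and the dithiane tolerates acid.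

Step 8
Reactants: 18 7-methoxy-2,2-dimethyl-6-[2-(2-phenylethyl)-1,3-dithian-2-yl]-2H-chromene-5,8-diol
Product: 19 Flemistrictin D, 1-(5,8-dihydroxy-7-methoxy-2,2-dimethyl-2H-chromen-6-yl)-3-phenylpropan-1-one
Conditions: MeI (excess), CaCO3, MeCN–H2O 4:1 (degassed), 45 °C, dark
Reagents that add atoms: water, O
Why: Alkylative dithiane hydrolysis (S-methylation, ring opening to an aryl-stabilised thionium ion, capture by water) is non-oxidative and near-neutral, so the hydroquinone and the chromene alkene should survive and the ketone should emerge hydrogen-bonded to the C5 hydroxyl.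

Compound list
1 | 3-phenylpropanal | O=CCCc1ccccc1 | starting material
2 | propane-1,3-dithiol | SCCCS | starting material
3 | 2-(2-phenylethyl)-1,3-dithiane | C(Cc1ccccc1)C1SCCCS1 | intermediate
4 | dimethyl squarate (3,4-dimethoxycyclobut-3-ene-1,2-dione) | COC1=C(OC)C(=O)C1=O | starting material
5 | 2-lithio-2-(2-phenylethyl)-1,3-dithiane (not isolated) | [Li]C1(CCc2ccccc2)SCCCS1 | intermediate
6 | lithium 2,3-dimethoxy-4-oxo-1-[2-(2-phenylethyl)-1,3-dithian-2-yl]cyclobut-2-en-1-olate (racemic, not isolated) | COC1=C(OC)C([O-])(C2(CCc3ccccc3)SCCCS2)C1=O.[Li+] | intermediate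
7 | 2,3-dimethoxy-4-oxo-1-[2-(2-phenylethyl)-1,3-dithian-2-yl]cyclobut-2-en-1-yl trifluoroacetate (racemic, not isolated) | COC1=C(OC)C(OC(=O)C(F)(F)F)(C2(CCc3ccccc3)SCCCS2)C1=O | intermediate
8 | 3-methoxy-4-[2-(2-phenylethyl)-1,3-dithian-2-yl]cyclobut-3-ene-1,2-dione | COC1=C(C2(CCc3ccccc3)SCCCS2)C(=O)C1=O | intermediate
9 | 2,2-dimethyl-2,3-dihydro-4H-pyran-4-one | CC1(C)CC(=O)C=CO1 | starting material
10 | 2,2-dimethyl-3,4-dihydro-2H-pyran-4-ol (racemic) | CC1(C)CC(O)C=CO1 | intermediate
11 | [(2,2-dimethyl-3,4-dihydro-2H-pyran-4-yl)oxy]tri(propan-2-yl)silane (racemic) | CC1(C)CC(O[Si](C(C)C)(C(C)C)C(C)C)C=CO1 | intermediate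
12 | [(6-lithio-2,2-dimethyl-3,4-dihydro-2H-pyran-4-yl)oxy]tri(propan-2-yl)silane (racemic, not isolated) | [Li]C1=CC(O[Si](C(C)C)(C(C)C)C(C)C)CC(C)(C)O1 | intermediate
13 | lithium alkoxide of 14 (diastereomer mixture, not isolated) | COC1=C(C2(CCc3ccccc3)SCCCS2)C(=O)C1([O-])C1=CC(O[Si](C(C)C)(C(C)C)C(C)C)CC(C)(C)O1.[Li+] | intermediate
14 | 4-[2,2-dimethyl-4-(triisopropylsilyloxy)-3,4-dihydro-2H-pyran-6-yl]-4-hydroxy-3-methoxy-2-[2-(2-phenylethyl)-1,3-dithian-2-yl]cyclobut-2-en-1-one (racemic diastereomer mixture) | COC1=C(C2(CCc3ccccc3)SCCCS2)C(=O)C1(O)C1=CC(O[Si](C(C)C)(C(C)C)C(C)C)CC(C)(C)O1 | intermediate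
15 | dienylketene from ring opening of 14: 4-hydroxy-3-methoxy-2-[2-(2-phenylethyl)-1,3-dithian-2-yl]-4-[2,2-dimethyl-4-(triisopropylsilyloxy)-3,4-dihydro-2H-pyran-6-yl]buta-1,3-dien-1-one, pyranyl group cis to the ketene-bearing carbon (racemic, not isolated) | O=C=C(C2(CCc3ccccc3)SCCCS2)/C(OC)=C(/O)C1=CC(O[Si](C(C)C)(C(C)C)C(C)C)CC(C)(C)O1 | intermediate
16 | 8-hydroxy-7-methoxy-2,2-dimethyl-6-[2-(2-phenylethyl)-1,3-dithian-2-yl]-4-(triisopropylsilyloxy)-3,4-dihydro-2H-chromen-5(4aH)-one (diastereomer mixture, not isolated) | O=C1C(C3(CCc4ccccc4)SCCCS3)=C(OC)C(O)=C2OC(C)(C)CC(O[Si](C(C)C)(C(C)C)C(C)C)C12 | intermediate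
17 | 7-methoxy-2,2-dimethyl-6-[2-(2-phenylethyl)-1,3-dithian-2-yl]-4-(triisopropylsilyloxy)chromane-5,8-diol (racemic) | Oc1c(C3(CCc4ccccc4)SCCCS3)c(OC)c(O)c2OC(C)(C)CC(O[Si](C(C)C)(C(C)C)C(C)C)c12 | intermediate
18 | 7-methoxy-2,2-dimethyl-6-[2-(2-phenylethyl)-1,3-dithian-2-yl]-2H-chromene-5,8-diol | Oc1c(C3(CCc4ccccc4)SCCCS3)c(OC)c(O)c2OC(C)(C)C=Cc12 | intermediate
19 | Flemistrictin D, 1-(5,8-dihydroxy-7-methoxy-2,2-dimethyl-2H-chromen-6-yl)-3-phenylpropan-1-one (achiral) | COc1c(O)c2c(c(O)c1C(=O)CCc1ccccc1)C=CC(C)(C)O2 | target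

Total step count: 8. Longest linear sequence: 6 steps (1, 2, 5, 6, 7, 8; the pyran branch 3, 4, 5, 6, 7, 8 is equally long).

Steps most likely to fail

Step 6. The ring-opened ketene may be captured by the carbinol oxygen (inward rotation of the hydroxyl, lactone formation), or the electron-rich hydroquinone may oxidise during isolation. The fallback sets out from 13 and comes back at 18. The lithium alkoxide 13 is quenched with TMSCl instead of NH4Cl to give the O-silylated precursor 4-[2,2-dimethyl-4-(triisopropylsilyloxy)-3,4-dihydro-2H-pyran-6-yl]-3-methoxy-2-[2-(2-phenylethyl)-1,3-dithian-2-yl]-4-(trimethylsilyloxy)cyclobut-2-en-1-one F1, which has no free hydroxyl to attack the ketene. Thermolysis in degassed toluene at 110 °C should then give the mono-silylated, oxidation-resistant hydroquinone 7-methoxy-2,2-dimethyl-6-[2-(2-phenylethyl)-1,3-dithian-2-yl]-4-(triisopropylsilyloxy)-8-(trimethylsilyloxy)chroman-5-ol F2. The acid treatment of step 7 with aqueous work-up removes the aryl TMS ether together with the C4 silyloxy group and delivers 18.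

Step 8. The thiophile may oxidise the hydroquinone, a phenol may be O-methylated, or hydrolysis of the hindered thioketal may stall. The fallback sets out from 18 and comes back at 19. The unmasking is run deliberately at the quinone oxidation level: PhI(OCOCF3)2 (excess) in aqueous MeCN at 0 °C should oxidise the hydroquinone and cleave the dithiane oxidatively to give 7-methoxy-2,2-dimethyl-6-(3-phenylpropanoyl)-2H-chromene-5,8-dione F3. Reduction with aqueous Na2S2O4 in EtOAc then returns the hydroquinone 19.

Step 5. C6 lithiation may be incomplete under base-limited conditions, or residual alkyllithium may attack the dione. The fallback sets out from 11 and comes back at 12. Compound 11 is lithiated with excess t-BuLi (THF, −78 → 0 °C) and quenched with Bu3SnCl to give the isolable stannane tributyl[6,6-dimethyl-4-(triisopropylsilyloxy)-5,6-dihydro-4H-pyran-2-yl]stannane F4, which is purified. Tin–lithium exchange with exactly one equivalent of n-BuLi (THF, −78 °C) regenerates vinyllithium 12 free of other bases, and addition to 8 continues as in step 5.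

Further compounds
F1 | step 6 | 4-[2,2-dimethyl-4-(triisopropylsilyloxy)-3,4-dihydro-2H-pyran-6-yl]-3-methoxy-2-[2-(2-phenylethyl)-1,3-dithian-2-yl]-4-(trimethylsilyloxy)cyclobut-2-en-1-one | COC1=C(C2(CCc3ccccc3)SCCCS2)C(=O)C1(O[Si](C)(C)C)C1=CC(O[Si](C(C)C)(C(C)C)C(C)C)CC(C)(C)O1
F2 | step 6 | 7-methoxy-2,2-dimethyl-6-[2-(2-phenylethyl)-1,3-dithian-2-yl]-4-(triisopropylsilyloxy)-8-(trimethylsilyloxy)chroman-5-ol | Oc1c(C3(CCc4ccccc4)SCCCS3)c(OC)c(O[Si](C)(C)C)c2OC(C)(C)CC(O[Si](C(C)C)(C(C)C)C(C)C)c12
F3 | step 8 | 7-methoxy-2,2-dimethyl-6-(3-phenylpropanoyl)-2H-chromene-5,8-dione | O=C1C(C(=O)CCc2ccccc2)=C(OC)C(=O)C2=C1C=CC(C)(C)O2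
F4 | step 5 | tributyl[6,6-dimethyl-4-(triisopropylsilyloxy)-5,6-dihydro-4H-pyran-2-yl]stannane | CCCC[Sn](CCCC)(CCCC)C1=CC(O[Si](C(C)C)(C(C)C)C(C)C)CC(C)(C)O1
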